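## Retrosynthetic overview

1. Target ⇒ open C6–C7, the bond germacrene A synthase forms between farnesyl C1 and C10. The precursor is an acyclic farnesane-type epoxy-aldehyde whose C7=C11 olefin already sits in a 3-(bromomethyl)butenolide. An allyl-chromium closure makes the ten-membered ring last and sets C6 and C7.
2. Butenolide ⇒ acylation of the C8 hydroxyl by the C12 acid (the lactone C–O bond of the biosynthesis) using 2-(bromomethyl)acrylic acid, then C7=C11 ring-closing metathesis.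
3. C8/C9 anti-diol ⇒ (E)-γ-silyloxyallylboration of the C9 enal made from geranyl acetate by SeO2 oxidation.
4. 4,5-Oxirane ⇒ Sharpless epoxidation of the geraniol-type allylic alcohol; C6 aldehyde by oxidation.
5. Ring order: oxirane → butenolide → ten-membered carbocycle. The last closure turns the butenolide into the trans-fused α-methylene-γ-lactone.

Assumption: germacrane numbering is used for the target and late intermediates (C6 carbinol, C7 ring-fusion carbon, C8 lactone-oxygen carbon, C9 isobutyrate carbon); the target is read as (4S,5S,6S,7S,8R,9S,1(10)E).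

## Route

Step 1
Reactants: 1 geranyl acetate
Product: 2 (2E,6E)-3,7-dimethyl-8-oxoocta-2,6-dien-1-yl acetate
Conditions: SeO2 (1.2 equiv), 1,4-dioxane, 80 °C
Reagents that add atoms: selenium dioxide, O=[Se]=O
Why: Riley allylic oxidation (ene reaction then [2,3]-sigmatropic shift) attacks the E-methyl of the electron-richer 6,7-olefin, the 2,3-olefin being deactivated by the allylic acetate, and stoichiometric SeO2 carries the allylic alcohol on to the (E)-enal; no stereocentre is formed.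

Step 2
Reactants: 2 (2E,6E)-3,7-dimethyl-8-oxoocta-2,6-dien-1-yl acetate; 3 2-[(1E)-3-{[tert-butyl(dimethyl)silyl]oxy}prop-1-en-1-yl]-4,4,5,5-tetramethyl-1,3,2-dioxaborolane
Product: 6 (2E,6E,8S,9R)-9-[(tert-butyldimethylsilyl)oxy]-8-hydroxy-3,7-dimethylundeca-2,6,10-trien-1-yl acetate, via allylboronate 4 (not isolated), via borate ester 5 (not isolated)
Conditions: 3 (1.5 equiv), [Ir(cod)(PPh2Me)2]PF6 (2 mol %, H2-activated), THF, rt; then toluene, 2, (R)-TRIP phosphoric acid (5 mol %), 4 Å MS, −30 °C; aq NaHCO3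
Reagents that add atoms: none
Why: An iridium-hydride 1,3-hydrogen shift converts 3 into the (E)-γ-silyloxyallylboronate 4, which adds to the enal in a chiral-phosphoric-acid-catalysed allylboration through a Zimmerman–Traxler chair, the E-boronate giving the 8,9-anti relationship and (R)-TRIP directing attack to the Re face of the aldehyde to set 8S and hence 9R.

Step 3
Reactants: 6 (2E,6E,8S,9R)-9-[(tert-butyldimethylsilyl)oxy]-8-hydroxy-3,7-dimethylundeca-2,6,10-trien-1-yl acetate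
Product: 7 (2E,6E,8S,9R)-1-acetoxy-9-[(tert-butyldimethylsilyl)oxy]-3,7-dimethylundeca-2,6,10-trien-8-yl 2-methylpropanoate
Conditions: (iPrCO)2O (2 equiv), Et3N (3 equiv), DMAP (20 mol %), CH2Cl2, 0 °C to rt
Reagents that add atoms: isobutyric anhydride, CC(C)C(=O)OC(=O)C(C)C
Why: DMAP-catalysed acyl transfer esterifies the only free hydroxyl without breaking its C–O bond, so 8S is retained.

Step 4
Reactants: 7 (2E,6E,8S,9R)-1-acetoxy-9-[(tert-butyldimethylsilyl)oxy]-3,7-dimethylundeca-2,6,10-trien-8-yl 2-methylpropanoate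
Product: 8 (2E,6E,8S,9R)-9-[(tert-butyldimethylsilyl)oxy]-1-hydroxy-3,7-dimethylundeca-2,6,10-trien-8-yl 2-methylpropanoate
Conditions: K2CO3 (0.2 equiv), MeOH, 0 °C, stopped at full conversion of 7
Reagents that add atoms: none
Why: Base-catalysed transesterification (methanolysis) removes the unhindered primary allylic acetate much faster than the α-branched isobutyrate on a hindered secondary carbinol, and the neighbouring silyl ether leaves no free hydroxyl for acyl migration.

Step 5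
Reactants: 8 (2E,6E,8S,9R)-9-[(tert-butyldimethylsilyl)oxy]-1-hydroxy-3,7-dimethylundeca-2,6,10-trien-8-yl 2-methylpropanoate
Product: 9 (3E,5S,6R)-6-[(tert-butyldimethylsilyl)oxy]-1-[(2S,3S)-3-(hydroxymethyl)-2-methyloxiran-2-yl]-4-methylocta-3,7-dien-5-yl 2-methylpropanoate
Conditions: Ti(OiPr)4 (10 mol %), diisopropyl L-(+)-tartrate (12 mol %), TBHP (2 equiv), 4 Å MS, CH2Cl2, −20 °C
Reagents that add atoms: tert-butyl hydroperoxide, CC(C)(C)OO
Why: Sharpless asymmetric epoxidation acts only on the olefin of the free primary allylic alcohol, and the L-(+)-tartrate complex delivers oxygen to the face that gives the (2S,3S)-oxirane, as with geraniol.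

Step 6
Reactants: 9 (3E,5S,6R)-6-[(tert-butyldimethylsilyl)oxy]-1-[(2S,3S)-3-(hydroxymethyl)-2-methyloxiran-2-yl]-4-methylocta-3,7-dien-5-yl 2-methylpropanoate
Product: 10 (3E,5S,6R)-6-hydroxy-1-[(2S,3S)-3-(hydroxymethyl)-2-methyloxiran-2-yl]-4-methylocta-3,7-dien-5-yl 2-methylpropanoate
Conditions: HF·pyridine, pyridine, THF, 0 °C to rt
Reagents that add atoms: none
Why: Fluoride-driven desilylation under buffered, non-basic conditions frees the secondary hydroxyl without 1,2-migration of the neighbouring isobutyrate, Payne rearrangement or oxirane opening.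

Step 7
Reactants: 10 (3E,5S,6R)-6-hydroxy-1-[(2S,3S)-3-(hydroxymethyl)-2-methyloxiran-2-yl]-4-methylocta-3,7-dien-5-yl 2-methylpropanoate
Product: 11 (3E,5S,6R)-1-[(2S,3R)-3-formyl-2-methyloxiran-2-yl]-6-hydroxy-4-methylocta-3,7-dien-5-yl 2-methylpropanoate
Conditions: TEMPO (10 mol %), PhI(OAc)2 (1.1 equiv), CH2Cl2, 0 °C to rt
Reagents that add atoms: none
Why: The sterically demanding oxoammonium oxidant (TEMPO/PhI(OAc)2 oxidation) takes the primary carbinol far faster than the hindered secondary allylic one and is non-basic, so the oxirane carbon next to the aldehyde keeps its configuration (descriptor changes to R by priority only).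

Step 8
Reactants: 11 (3E,5S,6R)-1-[(2S,3R)-3-formyl-2-methyloxiran-2-yl]-6-hydroxy-4-methylocta-3,7-dien-5-yl 2-methylpropanoate; 12 2-(bromomethyl)prop-2-enoic acid
Product: 13 (3E,5S,6R)-6-{[2-(bromomethyl)prop-2-enoyl]oxy}-1-[(2S,3R)-3-formyl-2-methyloxiran-2-yl]-4-methylocta-3,7-dien-5-yl 2-methylpropanoate
Conditions: 12 (1.5 equiv), N,N'-diisopropylcarbodiimide (1.6 equiv), DMAP (5 mol %), CH2Cl2, −20 to 0 °C
Reagents that add atoms: none
Why: Steglich esterification acylates the remaining hydroxyl with retention, forming the C8 oxygen–C12 acyl bond of the future lactone; DMAP is kept low and cold to limit its SN2' attack on the allylic bromide.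

Step 9
Reactants: 13 (3E,5S,6R)-6-{[2-(bromomethyl)prop-2-enoyl]oxy}-1-[(2S,3R)-3-formyl-2-methyloxiran-2-yl]-4-methylocta-3,7-dien-5-yl 2-methylpropanoate
Product: 14 (1S,2E)-1-[(2R)-4-(bromomethyl)-5-oxo-2,5-dihydrofuran-2-yl]-5-[(2S,3R)-3-formyl-2-methyloxiran-2-yl]-2-methylpent-2-en-1-yl 2-methylpropanoate
Conditions: second-generation Hoveyda–Grubbs catalyst (10 mol %), toluene (5 mM), 70 °C, argon sparge
Reagents that add atoms: none
Why: Ring-closing metathesis between the monosubstituted vinyl group and the 1,1-disubstituted acrylate closes the five-membered butenolide as in methacrylate-to-α-substituted-butenolide closures, with the trisubstituted olefin, aldehyde, oxirane and allylic bromide as spectators and no stereocentre touched.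

Step 10
Reactants: 14 (1S,2E)-1-[(2R)-4-(bromomethyl)-5-oxo-2,5-dihydrofuran-2-yl]-5-[(2S,3R)-3-formyl-2-methyloxiran-2-yl]-2-methylpent-2-en-1-yl 2-methylpropanoate
Product: 17 (4S,5S,6S,7S,8R,9S,1(10)E)-4,5-epoxy-6-hydroxy-9-(2-methylpropanoyloxy)germacra-1(10),11(13)-dien-12,8-olide (CNP0220196.1), via allylchromium dichloride 15 (not isolated), via chromium alkoxide 16 (not isolated)
Conditions: CrCl2 (10 equiv), THF, rt, 14 added by syringe pump over 10 h to 1 mM; pH 7 phosphate buffer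
Reagents that add atoms: none
Why: Proposed new method: two CrCl2 reduce the allylic bromide to σ-allylchromium 15, whose γ-carbon (C7, the butenolide β-carbon) adds to the chromium-bound aldehyde through a six-membered chair in which the ring-locked E-type allyl unit gives the 6,7-anti relationship, attack anti to the C9 chain on C8 gives the trans-fused lactone and Felkin–Anh approach (oxirane C–O anti to the forming bond) gives the 5,6-anti carbinol, i.e. 6S and 7S, while the poorly nucleophilic trivalent chromium alkoxide 16 should not translactonise; the closest known reactions are the intermolecular chromium-mediated allylation of aldehydes with 3-(bromomethyl)furan-2(5H)-one and the intramolecular Nozaki–Hiyama closure of ω-formyl 2-(bromomethyl)alk-2-enoates to germacranolides.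

## Compound list

1 | geranyl acetate, (2E)-3,7-dimethylocta-2,6-dien-1-yl acetate | CC(=O)OC/C=C(\C)CCC=C(C)C | starting material
2 | (2E,6E)-3,7-dimethyl-8-oxoocta-2,6-dien-1-yl acetate | CC(=O)OC/C=C(\C)CC/C=C(\C)C=O | intermediate
3 | 2-[(1E)-3-{[tert-butyl(dimethyl)silyl]oxy}prop-1-en-1-yl]-4,4,5,5-tetramethyl-1,3,2-dioxaborolane | CC(C)(C)[Si](C)(C)OC/C=C/B1OC(C)(C)C(C)(C)O1 | starting material
4 | 2-[(2E)-3-{[tert-butyl(dimethyl)silyl]oxy}prop-2-en-1-yl]-4,4,5,5-tetramethyl-1,3,2-dioxaborolane (allylboronate, not isolated) | CC(C)(C)[Si](C)(C)O/C=C/CB1OC(C)(C)C(C)(C)O1 | intermediate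
5 | (2E,6E,8S,9R)-9-[(tert-butyldimethylsilyl)oxy]-3,7-dimethyl-8-[(4,4,5,5-tetramethyl-1,3,2-dioxaborolan-2-yl)oxy]undeca-2,6,10-trien-1-yl acetate (borate ester, not isolated) | CC(=O)OC/C=C(\C)CC/C=C(\C)[C@H](OB1OC(C)(C)C(C)(C)O1)[C@H](O[Si](C)(C)C(C)(C)C)C=C | intermediate
6 | (2E,6E,8S,9R)-9-[(tert-butyldimethylsilyl)oxy]-8-hydroxy-3,7-dimethylundeca-2,6,10-trien-1-yl acetate | CC(=O)OC/C=C(\C)CC/C=C(\C)[C@H](O)[C@H](O[Si](C)(C)C(C)(C)C)C=C | intermediate
7 | (2E,6E,8S,9R)-1-acetoxy-9-[(tert-butyldimethylsilyl)oxy]-3,7-dimethylundeca-2,6,10-trien-8-yl 2-methylpropanoate | CC(=O)OC/C=C(\C)CC/C=C(\C)[C@H](OC(=O)C(C)C)[C@H](O[Si](C)(C)C(C)(C)C)C=C | intermediate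
8 | (2E,6E,8S,9R)-9-[(tert-butyldimethylsilyl)oxy]-1-hydroxy-3,7-dimethylundeca-2,6,10-trien-8-yl 2-methylpropanoate | OC/C=C(\C)CC/C=C(\C)[C@H](OC(=O)C(C)C)[C@H](O[Si](C)(C)C(C)(C)C)C=C | intermediate
9 | (3E,5S,6R)-6-[(tert-butyldimethylsilyl)oxy]-1-[(2S,3S)-3-(hydroxymethyl)-2-methyloxiran-2-yl]-4-methylocta-3,7-dien-5-yl 2-methylpropanoate | OC[C@@H]1O[C@@]1(C)CC/C=C(\C)[C@H](OC(=O)C(C)C)[C@H](O[Si](C)(C)C(C)(C)C)C=C | intermediate
10 | (3E,5S,6R)-6-hydroxy-1-[(2S,3S)-3-(hydroxymethyl)-2-methyloxiran-2-yl]-4-methylocta-3,7-dien-5-yl 2-methylpropanoate | OC[C@@H]1O[C@@]1(C)CC/C=C(\C)[C@H](OC(=O)C(C)C)[C@H](O)C=C | intermediate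
11 | (3E,5S,6R)-1-[(2S,3R)-3-formyl-2-methyloxiran-2-yl]-6-hydroxy-4-methylocta-3,7-dien-5-yl 2-methylpropanoate | O=C[C@@H]1O[C@@]1(C)CC/C=C(\C)[C@H](OC(=O)C(C)C)[C@H](O)C=C | intermediate
12 | 2-(bromomethyl)prop-2-enoic acid | C=C(CBr)C(=O)O | starting material
13 | (3E,5S,6R)-6-{[2-(bromomethyl)prop-2-enoyl]oxy}-1-[(2S,3R)-3-formyl-2-methyloxiran-2-yl]-4-methylocta-3,7-dien-5-yl 2-methylpropanoate | O=C[C@@H]1O[C@@]1(C)CC/C=C(\C)[C@H](OC(=O)C(C)C)[C@H](OC(=O)C(=C)CBr)C=C | intermediate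
14 | (1S,2E)-1-[(2R)-4-(bromomethyl)-5-oxo-2,5-dihydrofuran-2-yl]-5-[(2S,3R)-3-formyl-2-methyloxiran-2-yl]-2-methylpent-2-en-1-yl 2-methylpropanoate | O=C[C@@H]1O[C@@]1(C)CC/C=C(\C)[C@H](OC(=O)C(C)C)[C@@H]1OC(=O)C(CBr)=C1 | intermediate
15 | allylchromium dichloride derived from 14 (CH2Br replaced by CH2CrCl2, not isolated) | O=C[C@@H]1O[C@@]1(C)CC/C=C(\C)[C@H](OC(=O)C(C)C)[C@@H]1OC(=O)C(C[Cr](Cl)Cl)=C1 | intermediate
16 | dichlorochromium alkoxide of 17 at the C6 oxygen (not isolated) | C=C1C(=O)O[C@@H]2[C@@H]1[C@H](O[Cr](Cl)Cl)[C@@H]1O[C@@]1(C)CC/C=C(\C)[C@@H]2OC(=O)C(C)C | intermediate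
17 | (4S,5S,6S,7S,8R,9S,1(10)E)-4,5-epoxy-6-hydroxy-9-(2-methylpropanoyloxy)germacra-1(10),11(13)-dien-12,8-olide, CNP0220196.1 | C=C1C(=O)O[C@@H]2[C@@H]1[C@H](O)[C@@H]1O[C@@]1(C)CC/C=C(\C)[C@@H]2OC(=O)C(C)C | target

## Step count and risks

Total step count: 10. Longest linear sequence: 10 steps (1 → 17; 3 and 12 are purchased).

Most likely to fail:

Step 10 (ring closure and its three stereochemical preferences; oligomerisation, cis-fused lactone or C6 epimer are the failure modes). Fallback from 14, returning at 17: replace the reducing metal by a boron template. B2pin2 and Pd2(dba)3 (zerovalent palladium) in toluene at 50 °C exchange bromide for boron to give (1S,2E)-5-[(2S,3R)-3-formyl-2-methyloxiran-2-yl]-2-methyl-1-{(2R)-5-oxo-4-[(4,4,5,5-tetramethyl-1,3,2-dioxaborolan-2-yl)methyl]-2,5-dihydrofuran-2-yl}pent-2-en-1-yl 2-methylpropanoate F1. Heating F1 at 1 mM in toluene (90 °C) gives a metal-free intramolecular allylboration through a closed chair, with the same anti sense, and hydrolysis of the borate gives 17.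

Step 2 (enantio- and diastereocontrol on an α-branched enal with an acid-sensitive silyl enol ether reagent). Fallback from 2 and 3, returning at 7: give up enantioselective C–C formation. After the same iridium isomerisation, the uncatalysed addition (toluene, rt, no phosphoric acid) is still anti-selective. It gives, through 5 and its mirror-image (2E,6E,8R,9S)-borate ester F2, the racemate made of 6 and its enantiomer (2E,6E,8R,9S)-9-[(tert-butyldimethylsilyl)oxy]-8-hydroxy-3,7-dimethylundeca-2,6,10-trien-1-yl acetate F3. Acylative kinetic resolution with isobutyric anhydride and the (R)-configured amidine catalyst CF3-PIP (the alkenyl group of 6 taking the role of the aryl group of a benzylic alcohol) then converts 6 directly into 7 and leaves F3 behind, so resolution and step 3 are merged.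

Step 9 (metathesis of a 1,1-disubstituted bromomethyl acrylate in the presence of a free epoxy-aldehyde). Fallback from 10, returning at 14: close the butenolide before the aldehyde exists. TESCl and imidazole at −78 °C silylate only the primary hydroxyl, giving (3E,5S,6R)-6-hydroxy-4-methyl-1-[(2S,3S)-2-methyl-3-{[(triethylsilyl)oxy]methyl}oxiran-2-yl]octa-3,7-dien-5-yl 2-methylpropanoate F4. Esterification with 12 as in step 8 gives (3E,5S,6R)-6-{[2-(bromomethyl)prop-2-enoyl]oxy}-4-methyl-1-[(2S,3S)-2-methyl-3-{[(triethylsilyl)oxy]methyl}oxiran-2-yl]octa-3,7-dien-5-yl 2-methylpropanoate F5. Ring-closing metathesis, now on a substrate without aldehyde, gives (1S,2E)-1-[(2R)-4-(bromomethyl)-5-oxo-2,5-dihydrofuran-2-yl]-2-methyl-5-[(2S,3S)-2-methyl-3-{[(triethylsilyl)oxy]methyl}oxiran-2-yl]pent-2-en-1-yl 2-methylpropanoate F6. HF·pyridine gives (1S,2E)-1-[(2R)-4-(bromomethyl)-5-oxo-2,5-dihydrofuran-2-yl]-5-[(2S,3S)-3-(hydroxymethyl)-2-methyloxiran-2-yl]-2-methylpent-2-en-1-yl 2-methylpropanoate F7, and buffered Dess–Martin oxidation of F7 gives 14.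

## Further compounds

F1 | step 10 | (1S,2E)-5-[(2S,3R)-3-formyl-2-methyloxiran-2-yl]-2-methyl-1-{(2R)-5-oxo-4-[(4,4,5,5-tetramethyl-1,3,2-dioxaborolan-2-yl)methyl]-2,5-dihydrofuran-2-yl}pent-2-en-1-yl 2-methylpropanoate | O=C[C@@H]1O[C@@]1(C)CC/C=C(\C)[C@H](OC(=O)C(C)C)[C@@H]1OC(=O)C(CB2OC(C)(C)C(C)(C)O2)=C1
F2 | step 2 | (2E,6E,8R,9S)-9-[(tert-butyldimethylsilyl)oxy]-3,7-dimethyl-8-[(4,4,5,5-tetramethyl-1,3,2-dioxaborolan-2-yl)oxy]undeca-2,6,10-trien-1-yl acetate | CC(=O)OC/C=C(\C)CC/C=C(\C)[C@@H](OB1OC(C)(C)C(C)(C)O1)[C@@H](O[Si](C)(C)C(C)(C)C)C=C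
F3 | step 2 | (2E,6E,8R,9S)-9-[(tert-butyldimethylsilyl)oxy]-8-hydroxy-3,7-dimethylundeca-2,6,10-trien-1-yl acetate | CC(=O)OC/C=C(\C)CC/C=C(\C)[C@@H](O)[C@@H](O[Si](C)(C)C(C)(C)C)C=C
F4 | step 9 | (3E,5S,6R)-6-hydroxy-4-methyl-1-[(2S,3S)-2-methyl-3-{[(triethylsilyl)oxy]methyl}oxiran-2-yl]octa-3,7-dien-5-yl 2-methylpropanoate | CC[Si](CC)(CC)OC[C@@H]1O[C@@]1(C)CC/C=C(\C)[C@H](OC(=O)C(C)C)[C@H](O)C=C
F5 | step 9 | (3E,5S,6R)-6-{[2-(bromomethyl)prop-2-enoyl]oxy}-4-methyl-1-[(2S,3S)-2-methyl-3-{[(triethylsilyl)oxy]methyl}oxiran-2-yl]octa-3,7-dien-5-yl 2-methylpropanoate | CC[Si](CC)(CC)OC[C@@H]1O[C@@]1(C)CC/C=C(\C)[C@H](OC(=O)C(C)C)[C@H](OC(=O)C(=C)CBr)C=C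
F6 | step 9 | (1S,2E)-1-[(2R)-4-(bromomethyl)-5-oxo-2,5-dihydrofuran-2-yl]-2-methyl-5-[(2S,3S)-2-methyl-3-{[(triethylsilyl)oxy]methyl}oxiran-2-yl]pent-2-en-1-yl 2-methylpropanoate | CC[Si](CC)(CC)OC[C@@H]1O[C@@]1(C)CC/C=C(\C)[C@H](OC(=O)C(C)C)[C@@H]1OC(=O)C(CBr)=C1
F7 | step 9 | (1S,2E)-1-[(2R)-4-(bromomethyl)-5-oxo-2,5-dihydrofuran-2-yl]-5-[(2S,3S)-3-(hydroxymethyl)-2-methyloxiran-2-yl]-2-methylpent-2-en-1-yl 2-methylpropanoate | OC[C@@H]1O[C@@]1(C)CC/C=C(\C)[C@H](OC(=O)C(C)C)[C@@H]1OC(=O)C(CBr)=C1
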